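**Retrosynthetic overview**
- Target ⇐ C8–O acylation of the epoxy alcohol core with (2R,3R)-3-chloro-2-hydroxy-2-methylbutanoic acid, itself made from (R)-lactic acid by self-regeneration of the stereocentre.
- cis-4,5-Oxirane ⇐ bromohydrin formation and ring closure on the (4Z)-macrolactone, face set by C6/C7; C9 acetate by silyl-to-acetyl exchange.
- Ten-membered carbocycle, then the trans α-methylene-γ-lactone ⇐ chromium-electrocatalysed intramolecular allylation forming C6–C7 (Z-enal + 2-(bromomethyl)enoate) with lactonization in the same flask.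
- Seco chain ⇐ Baylis–Hillman/SN2′ bromination at C7; C10=C1 by aldol condensation of 2-deoxy-L-ribonolactone (C7–C10 and C14; stereocentres C8, C9) with a nerol-derived C1–C6 aldehyde.
- Ring order: sugar γ-lactone opened → carbocycle → trans-γ-lactone → oxirane.

Assumption: carbons are numbered as in germacranes (C1–C15; lactone carbonyl C12, ester carbon C14). The SMILES is read as the cis-4,5-epoxide (4R,5S) with 6S,7R,8S,9R and a (2R,3R) side chain; 2-deoxy-L-ribose, nerol and (R)-lactic acid are bought.

**Route**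

Step 1
Reactants: 1 2-deoxy-L-ribose
Product: 2 2-deoxy-L-ribono-1,4-lactone
Conditions: Br2, H2O, rt, 4 d
Reagents that add atoms: none
Why: Bromine-water oxidation of the aldose lactol to the γ-lactone leaves both stereocentres (later C9 and C8) untouched and differentiates O8 (ring oxygen) from O9 and O7.

Step 2
Reactants: 2 2-deoxy-L-ribono-1,4-lactone
Product: 3 3,5-bis-O-(triethylsilyl)-2-deoxy-L-ribono-1,4-lactone
Conditions: Et3SiCl, imidazole, DMF, 0 °C to rt
Reagents that add atoms: chlorotriethylsilane, CC[Si](Cl)(CC)CC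
Why: Standard silylation of both free hydroxyls gives a β-silyloxy lactone whose enolate does not β-eliminate at low temperature.

Step 3
Reactants: 4 nerol
Product: 5 neryl 4-methoxybenzyl ether
Conditions: NaH, 4-methoxybenzyl chloride, Bu4NI (cat.), THF/DMF, 0 °C to rt
Reagents that add atoms: 4-methoxybenzyl chloride, COc1ccc(CCl)cc1
Why: Williamson etherification protects the future C6 oxygen while keeping the Z-olefin that becomes the cis-4,5 unit.

Step 4
Reactants: 5 neryl 4-methoxybenzyl ether
Product: 7 (4Z)-6-[(4-methoxybenzyl)oxy]-4-methylhex-4-enal, via terminal epoxide 6 (not isolated)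
Conditions: mCPBA, CH2Cl2, −20 to 0 °C; then H5IO6, THF/H2O, 0 °C
Reagents that add atoms: mCPBA, O=C(OO)c1cccc(Cl)c1
Why: Prilezhaev epoxidation picks the more electron-rich distal trisubstituted olefin (the allylic-ether olefin is deactivated) and periodic acid cleaves the epoxide to the C1 aldehyde.

Step 5
Reactants: 3 3,5-bis-O-(triethylsilyl)-2-deoxy-L-ribono-1,4-lactone; 7 (4Z)-6-[(4-methoxybenzyl)oxy]-4-methylhex-4-enal
Product: 10 (3E,4R,5S)-3-[(4Z)-6-(4-methoxybenzyloxy)-4-methylhex-4-en-1-ylidene]-4-(triethylsilyloxy)-5-[(triethylsilyloxy)methyl]oxolan-2-one, via aldol adduct 8 (not isolated), via aldol mesylate 9 (not isolated)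
Conditions: LiN(SiMe3)2, THF, −78 °C; 7; then MsCl, −78 to 0 °C; then DBU, 0 °C to rt
Reagents that add atoms: none
Why: Lactone-enolate aldol addition, mesylation of the aldolate and E1cB elimination form C10=C1 as the E-alkylidene lactone (C2 cis to C9), because only the exocyclic mesylate is a leaving group and the silyloxy group at C9 is not.

Step 6
Reactants: 10 the (E)-alkylidene lactone
Product: 13 methyl (2E,6Z)-2-[(1R,2S)-2-(tert-butyldimethylsilyloxy)-1,3-bis(triethylsilyloxy)propyl]-8-(4-methoxybenzyloxy)-6-methylocta-2,6-dienoate, via lithium carboxylate 11 (not isolated), via hydroxy ester 12 (not isolated)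
Conditions: LiOH, THF/H2O, 0 °C; evaporate; MeI, DMF, 0 °C; then TBSOTf, 2,6-lutidine, CH2Cl2, −78 °C
Reagents that add atoms: lithium hydroxide, [Li+].[OH-]; iodomethane, CI; tert-butyldimethylsilyl triflate, CC(C)(C)[Si](C)(C)OS(=O)(=O)C(F)(F)F
Why: Saponification, SN2 methylation of the carboxylate and immediate silylation of the liberated C8 hydroxyl turn the sugar lactone into the C14 methyl ester before the γ-hydroxy ester can relactonize, giving O8 a protecting group distinct from O9 and O7.

Step 7
Reactants: 13 the tris-silyl methyl ester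
Product: 14 C7 aldehyde (13 with CH2OSiEt3 replaced by CHO)
Conditions: (COCl)2, DMSO, CH2Cl2, −78 to −40 °C; then Et3N
Reagents that add atoms: none
Why: Swern conditions cleave and oxidize a primary triethylsilyl ether directly while secondary triethylsilyl and tert-butyldimethylsilyl ethers survive, so no separate deprotection is needed.

Step 8
Reactants: 14 C7 aldehyde; 15 methyl acrylate
Product: 16 Baylis–Hillman adduct (C7 carbinol, mixture of epimers)
Conditions: DABCO (1 equiv), MeOH (cat.), neat 15, rt, 3 d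
Reagents that add atoms: none
Why: The Morita–Baylis–Hillman reaction of the activated α-silyloxy aldehyde installs C11–C13 and C12; the new carbinol centre is lost in the next step, so its configuration is irrelevant.

Step 9
Reactants: 16 Baylis–Hillman adduct
Product: 17 (Z)-2-(bromomethyl)enoate (C7=C11, CH2Br cis to C8)
Conditions: NBS, Me2S, CH2Cl2, −20 to 0 °C
Reagents that add atoms: N-bromosuccinimide, O=C1CCC(=O)N1Br
Why: Corey–Kim-type activation followed by SN2′ attack of bromide transposes the allylic system to the thermodynamically preferred Z primary bromide.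

Step 10
Reactants: 17 (Z)-2-(bromomethyl)enoate
Product: 19 (Z)-enal (C6 aldehyde), via allylic alcohol 18 (not isolated)
Conditions: DDQ, CH2Cl2/pH 7 buffer, 0 °C; then Dess–Martin periodinane, NaHCO3, CH2Cl2, 0 °C
Reagents that add atoms: none
Why: Oxidative removal of the 4-methoxybenzyl ether and buffered Dess–Martin oxidation give the Z-enal without Z/E isomerization and without touching the allylic bromide or silyl ethers.

Step 11
Reactants: 19 (Z)-enal allylic bromide
Product: 21 (4Z)-macrolactone with 8-OTBS, 9-OTES and C14 methyl ester, via seco hydroxy ester 20 (not isolated)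
Conditions: CrCl2 (20 mol%), Bu4NBr, DMF/THF, aluminium anode, nickel-foam cathode, undivided cell, 3 mA, 2.4 F/mol, slow addition of 19 (2 mM), rt; aq. citric acid
Reagents that add atoms: none
Why: Proposed new method: a chromium-electrocatalysed intramolecular 2-(methoxycarbonyl)allylation with lactonization, in which cathodically regenerated divalent chromium converts the allylic bromide into a σ-allyl trivalent chromium species that adds through C7 to the enal carbonyl in a closed six-membered transition state inside the forming ten-membered ring; Al3+ from the anode takes over the alkoxide, which then closes onto the C12 ester; ring strain is expected to enforce the anti (trans-lactone) C6/C7 relation, and with H8 eclipsing the allyl plane (A1,3 strain against C13) and the C9 chain anti to the incoming carbonyl, C6 should bond on the face syn to the C8 silyloxy group, giving the C6/C7 configuration of the target; the closest known reactions are stoichiometric CrCl2 Nozaki–Hiyama–Kishi macrocyclizations to germacranolides and intermolecular electrochemical chromium-catalysed Nozaki–Hiyama–Kishi couplings.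

Step 12
Reactants: 21 macrolactone
Product: 23 9-O-acetyl macrolactone (8-OTBS), via C9 alcohol 22 (not isolated)
Conditions: HF·pyridine, pyridine, THF, 0 °C; then Ac2O, DMAP, rt
Reagents that add atoms: acetic anhydride, CC(=O)OC(C)=O
Why: The secondary triethylsilyl ether is cleaved selectively in the presence of the tert-butyldimethylsilyl ether and the freed C9 hydroxyl is acetylated in the same flask with retention.

Step 13
Reactants: 23 9-O-acetyl macrolactone
Product: 25 cis-4,5-epoxide (8-OTBS, 9-OAc), via bromohydrin 24 (not isolated)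
Conditions: NBS, THF/H2O (4:1), 0 °C; then DBU, 0 °C to rt
Reagents that add atoms: water, O
Why: Halohydrin formation and epoxide closure: the bromonium ion should form on the face anti to C7 (the face peracids take in germacranolides), water opens it anti at tertiary C4 and base-induced SN2 closure places the oxirane oxygen on the opposite face, giving the cis-(4R,5S)-epoxide; the two electron-poor olefins do not react.

Step 14
Reactants: 25 cis-4,5-epoxide
Product: 26 8-hydroxy epoxy lactone
Conditions: HF·pyridine, pyridine, THF, 0 °C to rt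
Reagents that add atoms: none
Why: Buffered fluoride desilylation frees the C8 hydroxyl without opening the oxirane or moving the C9 acetate.

Step 15
Reactants: 27 (R)-lactic acid
Product: 28 (2R,5R)-2-tert-butyl-5-methyl-1,3-dioxolan-4-one
Conditions: pivalaldehyde, TsOH (cat.), H2SO4 (cat.), pentane, reflux (Dean–Stark); recrystallize at −78 °C
Reagents that add atoms: pivalaldehyde, CC(C)(C)C=O
Why: Acetalization gives the cis-dioxolanone, whose acetal centre is set by the lactic acid stereocentre (Seebach self-regeneration of stereocentres).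

Step 16
Reactants: 28 (2R,5R)-2-tert-butyl-5-methyl-1,3-dioxolan-4-one; 29 acetaldehyde
Product: 30 (2R,5S)-2-tert-butyl-5-[(1S)-1-hydroxyethyl]-5-methyl-1,3-dioxolan-4-one
Conditions: LiN(iPr)2, THF, −78 °C; then 29, −78 °C
Reagents that add atoms: none
Why: Aldol addition of the dioxolanone enolate occurs anti to the tert-butyl group (sets C2′) and through a Zimmerman–Traxler chair with the aldehyde methyl equatorial (sets the carbinol as 1S); selectivity at the carbinol is expected to be modest and the minor epimer is removed by chromatography.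

Step 17
Reactants: 30 aldol adduct
Product: 32 (2R,5R)-2-tert-butyl-5-[(1R)-1-chloroethyl]-5-methyl-1,3-dioxolan-4-one, via triflate 31 (not isolated)
Conditions: Tf2O, pyridine, CH2Cl2, −30 °C; then Bu4NCl, 0 °C to rt
Reagents that add atoms: tetrabutylammonium chloride, CCCC[N+](CCCC)(CCCC)CCCC.[Cl-]
Why: SN2 displacement of the triflate by chloride inverts the carbinol centre to the (R)-chloride (C3′); the electron-withdrawing neighbours suppress ionization and rearrangement.

Step 18
Reactants: 32 chloro dioxolanone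
Product: 33 (2R,3R)-3-chloro-2-hydroxy-2-methylbutanoic acid
Conditions: 6 M HCl, dioxane, 60 °C
Reagents that add atoms: none
Why: Acid hydrolysis of the acylal releases pivalaldehyde and the free α-hydroxy acid without touching either stereocentre.

Step 19
Reactants: 26 8-hydroxy epoxy lactone; 33 (2R,3R)-3-chloro-2-hydroxy-2-methylbutanoic acid
Product: 35 target CNP0185503.1, via mixed anhydride 34 (not isolated)
Conditions: 2,4,6-Cl3C6H2COCl, Et3N, toluene, rt; then 26, DMAP, rt
Reagents that add atoms: none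
Why: Yamaguchi esterification acylates the secondary C8 hydroxyl with retention; the hindered tertiary hydroxyl of the acid does not compete and the base is too weak to close the chlorohydrin.

**Compound list**

1 | 2-deoxy-L-ribose | O=CC[C@@H](O)[C@@H](O)CO | starting material
2 | 2-deoxy-L-ribono-1,4-lactone, (4R,5S)-4-hydroxy-5-(hydroxymethyl)oxolan-2-one | O=C1C[C@@H](O)[C@H](CO)O1 | intermediate
3 | (4R,5S)-4-(triethylsilyloxy)-5-[(triethylsilyloxy)methyl]oxolan-2-one | O=C1C[C@@H](O[Si](CC)(CC)CC)[C@H](CO[Si](CC)(CC)CC)O1 | intermediate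
4 | nerol, (2Z)-3,7-dimethylocta-2,6-dien-1-ol | CC(C)=CCC/C(C)=C\CO | starting material
5 | neryl 4-methoxybenzyl ether | CC(C)=CCC/C(C)=C\COCc1ccc(OC)cc1 | intermediate
6 | 6,7-epoxide of 5 (racemic at the epoxide CH) | CC1(C)OC1CC/C(C)=C\COCc1ccc(OC)cc1 | intermediate (not isolated)
7 | (4Z)-6-[(4-methoxybenzyl)oxy]-4-methylhex-4-enal | O=CCC/C(C)=C\COCc1ccc(OC)cc1 | intermediate
8 | aldol adduct of 3 and 7 (mixture at the two new centres) | O=C1C(C(O)CC/C(C)=C\COCc2ccc(OC)cc2)[C@@H](O[Si](CC)(CC)CC)[C@H](CO[Si](CC)(CC)CC)O1 | intermediate (not isolated)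
9 | mesylate of 8 | O=C1C(C(OS(C)(=O)=O)CC/C(C)=C\COCc2ccc(OC)cc2)[C@@H](O[Si](CC)(CC)CC)[C@H](CO[Si](CC)(CC)CC)O1 | intermediate (not isolated)
10 | (3E,4R,5S)-3-[(4Z)-6-(4-methoxybenzyloxy)-4-methylhex-4-en-1-ylidene]-4-(triethylsilyloxy)-5-[(triethylsilyloxy)methyl]oxolan-2-one | O=C1/C(=C/CC/C(C)=C\COCc2ccc(OC)cc2)[C@@H](O[Si](CC)(CC)CC)[C@H](CO[Si](CC)(CC)CC)O1 | intermediate
11 | lithium (2E,6Z)-2-[(1R,2S)-2-hydroxy-1,3-bis(triethylsilyloxy)propyl]-8-(4-methoxybenzyloxy)-6-methylocta-2,6-dienoate | [Li+].[O-]C(=O)/C(=C/CC/C(C)=C\COCc1ccc(OC)cc1)[C@@H](O[Si](CC)(CC)CC)[C@H](CO[Si](CC)(CC)CC)O | intermediate (not isolated)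
12 | methyl ester of 11 (free C8 hydroxyl) | COC(=O)/C(=C/CC/C(C)=C\COCc1ccc(OC)cc1)[C@@H](O[Si](CC)(CC)CC)[C@H](CO[Si](CC)(CC)CC)O | intermediate (not isolated)
13 | methyl (2E,6Z)-2-[(1R,2S)-2-(tert-butyldimethylsilyloxy)-1,3-bis(triethylsilyloxy)propyl]-8-(4-methoxybenzyloxy)-6-methylocta-2,6-dienoate | COC(=O)/C(=C/CC/C(C)=C\COCc1ccc(OC)cc1)[C@@H](O[Si](CC)(CC)CC)[C@H](CO[Si](CC)(CC)CC)O[Si](C)(C)C(C)(C)C | intermediate
14 | C7 aldehyde (13 with CH2OSiEt3 replaced by CHO) | COC(=O)/C(=C/CC/C(C)=C\COCc1ccc(OC)cc1)[C@@H](O[Si](CC)(CC)CC)[C@H](C=O)O[Si](C)(C)C(C)(C)C | intermediate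
15 | methyl acrylate | C=CC(=O)OC | starting material
16 | Baylis–Hillman adduct of 14 (C7 carbinol, epimer mixture) | COC(=O)/C(=C/CC/C(C)=C\COCc1ccc(OC)cc1)[C@@H](O[Si](CC)(CC)CC)[C@H](C(O)C(=C)C(=O)OC)O[Si](C)(C)C(C)(C)C | intermediate
17 | (Z)-2-(bromomethyl)enoate (C7=C11, 4-methoxybenzyl ether at C6) | COC(=O)/C(=C/CC/C(C)=C\COCc1ccc(OC)cc1)[C@@H](O[Si](CC)(CC)CC)[C@H](/C=C(\CBr)C(=O)OC)O[Si](C)(C)C(C)(C)C | intermediate
18 | C6 allylic alcohol of 17 | COC(=O)/C(=C/CC/C(C)=C\CO)[C@@H](O[Si](CC)(CC)CC)[C@H](/C=C(\CBr)C(=O)OC)O[Si](C)(C)C(C)(C)C | intermediate (not isolated)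
19 | (Z)-enal with C6 aldehyde and allylic bromide | COC(=O)/C(=C/CC/C(C)=C\C=O)[C@@H](O[Si](CC)(CC)CC)[C@H](/C=C(\CBr)C(=O)OC)O[Si](C)(C)C(C)(C)C | intermediate
20 | ten-membered seco hydroxy diester (C6 hydroxyl, C12 methyl ester) | C=C(C(=O)OC)[C@@H]1[C@H](O[Si](C)(C)C(C)(C)C)[C@H](O[Si](CC)(CC)CC)/C(C(=O)OC)=C\CC/C(C)=C\[C@H]1O | intermediate (not isolated)
21 | (4Z)-macrolactone: trans-fused 12,6-olide, 8-OTBS, 9-OTES, C14 methyl ester | C=C1C(=O)O[C@H]2[C@H]1[C@H](O[Si](C)(C)C(C)(C)C)[C@H](O[Si](CC)(CC)CC)/C(C(=O)OC)=C\CC/C(C)=C\2 | intermediate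
22 | C9 alcohol of 21 | C=C1C(=O)O[C@H]2[C@H]1[C@H](O[Si](C)(C)C(C)(C)C)[C@H](O)/C(C(=O)OC)=C\CC/C(C)=C\2 | intermediate (not isolated)
23 | 9-O-acetyl macrolactone (8-OTBS) | C=C1C(=O)O[C@H]2[C@H]1[C@H](O[Si](C)(C)C(C)(C)C)[C@H](OC(C)=O)/C(C(=O)OC)=C\CC/C(C)=C\2 | intermediate
24 | bromohydrin (C4 hydroxyl, C5 bromide, anti) | C=C1C(=O)O[C@H]2[C@H]1[C@H](O[Si](C)(C)C(C)(C)C)[C@H](OC(C)=O)/C(C(=O)OC)=C\CC[C@@](C)(O)[C@@H]2Br | intermediate (not isolated)
25 | cis-(4R,5S)-epoxide with 8-OTBS and 9-OAc | C=C1C(=O)O[C@H]2[C@H]1[C@H](O[Si](C)(C)C(C)(C)C)[C@H](OC(C)=O)/C(C(=O)OC)=C\CC[C@@]1(C)O[C@@H]21 | intermediate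
26 | 8-hydroxy epoxy lactone (9-OAc) | C=C1C(=O)O[C@H]2[C@H]1[C@H](O)[C@H](OC(C)=O)/C(C(=O)OC)=C\CC[C@@]1(C)O[C@@H]21 | intermediate
27 | (R)-lactic acid | C[C@@H](O)C(=O)O | starting material
28 | (2R,5R)-2-tert-butyl-5-methyl-1,3-dioxolan-4-one | C[C@H]1O[C@@H](C(C)(C)C)OC1=O | intermediate
29 | acetaldehyde | CC=O | starting material
30 | (2R,5S)-2-tert-butyl-5-[(1S)-1-hydroxyethyl]-5-methyl-1,3-dioxolan-4-one | C[C@@]1([C@H](C)O)O[C@@H](C(C)(C)C)OC1=O | intermediate
31 | triflate of 30 | C[C@@]1([C@H](C)OS(=O)(=O)C(F)(F)F)O[C@@H](C(C)(C)C)OC1=O | intermediate (not isolated)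
32 | (2R,5R)-2-tert-butyl-5-[(1R)-1-chloroethyl]-5-methyl-1,3-dioxolan-4-one | C[C@@]1([C@@H](C)Cl)O[C@@H](C(C)(C)C)OC1=O | intermediate
33 | (2R,3R)-3-chloro-2-hydroxy-2-methylbutanoic acid | OC(=O)[C@@](C)(O)[C@@H](C)Cl | intermediate
34 | mixed anhydride of 33 with 2,4,6-trichlorobenzoic acid | O=C(OC(=O)[C@@](C)(O)[C@@H](C)Cl)c1c(Cl)cc(Cl)cc1Cl | intermediate (not isolated)
35 | CNP0185503.1 | C=C1C(=O)O[C@H]2[C@H]1[C@H](OC(=O)[C@@](C)(O)[C@@H](C)Cl)[C@H](OC(C)=O)/C(C(=O)OC)=C\CC[C@@]1(C)O[C@@H]21 | target

**Step count**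

Total: 19 steps (steps 4, 5, 6, 10, 12, 13, 17 and 19 are telescoped one-flask sequences). Longest linear sequence: 13 steps (1, 2, 5–14, 19).

**Three steps most likely to fail**

Step 11 (proposed new electrocatalytic macrocyclization). Possible failures are direct cathodic reduction of the bromide or enal, oligomerization, Z-to-E drift of the enal, or the wrong face at C7. The fallback drops electrolysis and uses the known stoichiometric Nozaki–Hiyama protocol: it sets out from 19 with excess CrCl2 in THF/DMF under syringe-pump high dilution, as used for germacranolide ring closures, passes through 20 and comes back at 21. It makes no compound outside the list (F0).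

Step 13 (face of the oxirane). The prediction that electrophiles take the face anti to C7 rests on analogy with trans-germacranolides; if the ring exposes the other face, the bromohydrin sequence gives the 4,5-bis-epimeric epoxide. The fallback sets out from 23 and uses direct epoxidation with mCPBA/NaHCO3 in CH2Cl2 at 0 °C. This delivers oxygen syn to the face the electrophile takes, so it gives exactly the diastereomer the anti-addition/closure sequence cannot, and comes back at 25. It makes no compound outside the list (F0).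

Step 17 (SN2 chlorination next to a quaternary carbon). Elimination, neighbouring-group retention or no reaction are possible. The fallback sets out from 30 and activates the diol as a cyclic sulfate. Acid methanolysis (MeOH, TsOH) gives methyl (2S,3S)-2,3-dihydroxy-2-methylbutanoate F1. SOCl2/Et3N gives the cyclic sulfite F2, and RuCl3 (cat.)/NaIO4 gives methyl (4S,5S)-4,5-dimethyl-1,3,2-dioxathiolane-4-carboxylate 2,2-dioxide F3. LiCl in DMF opens F3 at the only secondary carbon with inversion to the lithium sulfate monoester F4, and dilute H2SO4/ether hydrolyses this to methyl (2R,3R)-3-chloro-2-hydroxy-2-methylbutanoate F5. 6 M HCl at 60 °C then gives the acid, so the fallback comes back at 33.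

Further compounds
F0 | step 11 | none | none
F0 | step 13 | none | none
F1 | step 17 | methyl (2S,3S)-2,3-dihydroxy-2-methylbutanoate | COC(=O)[C@@](C)(O)[C@H](C)O
F2 | step 17 | cyclic sulfite of F1 (mixture at sulfur) | COC(=O)[C@@]1(C)OS(=O)O[C@H]1C
F3 | step 17 | methyl (4S,5S)-4,5-dimethyl-1,3,2-dioxathiolane-4-carboxylate 2,2-dioxide | COC(=O)[C@@]1(C)OS(=O)(=O)O[C@H]1C
F4 | step 17 | lithium (2R,3R)-3-chloro-1-methoxy-2-methyl-1-oxobutan-2-yl sulfate | COC(=O)[C@@](C)(OS(=O)(=O)[O-])[C@@H](C)Cl.[Li+]
F5 | step 17 | methyl (2R,3R)-3-chloro-2-hydroxy-2-methylbutanoate | COC(=O)[C@@](C)(O)[C@@H](C)Cl
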